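**Plan**

1. Each half is numbered C1(OH), C2(aryl–aryl bond), C3, C4(OMe), C4a, C5(OH), C6, C7(Me), C8, C8a; ring A is C1–C4/C4a/C8a, ring B is C4a–C8a. C1–C2–C3–C4 of both halves, joined at C2–C2', is a 5,5'-dioxygenated 3,3'-bifuran in disguise, and C4a–C8a with the oxygen on C5 is a 3-alkoxybenzyne.
2. Retrosynthesis: the O-benzyl and O-methyl groups are traced back to a 1,1'-diol 4,4'-bis(silyl ether). C1–C8a and C4–C4a are then cut in both halves (retro aryne–furan [4+2] with ring opening). C2–C2' is cut last, to two 4-bromobutenolides, and the aryne is traced to orcinol.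
3. Forward: C2–C2' is made first by reductive homocoupling, and the dione is aromatised to the bis(silyloxyfuran). Both rings A are then annulated in one operation onto two orcinol-derived rings B, and three protecting-group steps finish the synthesis.
4. The aryne is released by iodine–lithium exchange on an o-iodoaryl triflate rather than by fluoride on an o-silylaryl triflate. Fluoride would also cleave the silyl dienol ethers of the bifuran and the aryl silyl ethers of the product.
5. Stereochemistry: the target has no stereocentre, and the 2,2'-axis (one oxygen and one hydrogen ortho on each side) is taken as freely rotating. The bridgehead centres of the cycloadduct vanish on aromatisation.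

Key step: step 6

**Route**

Step 1
Reactants: 1 orcinol (5-methylbenzene-1,3-diol)
Product: 2 2-iodo-5-methylbenzene-1,3-diol
Conditions: I2 (1.05 equiv), NaHCO3 (1.1 equiv), H2O, 0 °C to rt
Reagents that add atoms: iodine, [I][I]
Why: Electrophilic aromatic iodination of a resorcinol in aqueous bicarbonate is directed to the carbon between the two hydroxyls, which in 1 is also the only activated position not flanked by the methyl group, so the symmetric 2-iodide should be the main product.

Step 2
Reactants: 2 2-iodo-5-methylbenzene-1,3-diol
Product: 3 3-(benzyloxy)-2-iodo-5-methylphenol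
Conditions: BnBr (1.0 equiv), K2CO3 (1.0 equiv), acetone, 50 °C; recovered 2 recycled
Reagents that add atoms: benzyl bromide, BrCc1ccccc1
Why: Williamson etherification of one of two equivalent phenols, which with one equivalent of benzyl bromide should give the mono ether alongside separable bis-ether and unreacted 2 that is returned to the step.

Step 3
Reactants: 3 3-(benzyloxy)-2-iodo-5-methylphenol
Product: 4 3-(benzyloxy)-2-iodo-5-methylphenyl trifluoromethanesulfonate
Conditions: Tf2O (1.2 equiv), pyridine, CH2Cl2, 0 °C
Reagents that add atoms: trifluoromethanesulfonic anhydride, O=S(=O)(OS(=O)(=O)C(F)(F)F)C(F)(F)F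
Why: O-Sulfonylation of the remaining phenol with triflic anhydride and pyridine is routine even next to an ortho iodine, and it places the leaving group and the exchangeable halogen on adjacent carbons as an aryne precursor.

Step 4
Reactants: 5 4-bromofuran-2(5H)-one (two molecules)
Product: 6 [3,3'-bifuran]-5,5'(2H,2'H)-dione
Conditions: NiBr2(PPh3)2 (10 mol%), Zn dust (1.5 equiv), Et4NI (1 equiv), THF, 50 °C
Reagents that add atoms: none
Why: Nickel-catalysed reductive homocoupling of an alkenyl halide, in which zinc reduces divalent nickel to zerovalent nickel, this inserts into the activated vinylic C–Br bond of the β-bromo enoate and two alkenyl groups are joined at nickel by reductive elimination to form the future C2–C2' bond.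

Step 5
Reactants: 6 [3,3'-bifuran]-5,5'(2H,2'H)-dione
Product: 7 5,5'-bis(triisopropylsilyloxy)-3,3'-bifuran
Conditions: TIPSOTf (2.4 equiv), Et3N (3 equiv), CH2Cl2, 0 °C to rt; filtration through Et3N-deactivated silica
Reagents that add atoms: triisopropylsilyl trifluoromethanesulfonate, CC(C)[Si](OS(=O)(=O)C(F)(F)F)(C(C)C)C(C)C
Why: Soft enolisation of a butenolide to a 2-silyloxyfuran, in which the silyl triflate activates each lactone carbonyl and triethylamine removes a γ-proton from the ring O–CH2 group, the gain in furan aromaticity driving both rings to the silyl dienol ether.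

Step 6
Reactants: 7 5,5'-bis(triisopropylsilyloxy)-3,3'-bifuran; 4 3-(benzyloxy)-2-iodo-5-methylphenyl trifluoromethanesulfonate (2.6 equiv)
Product: 10 5,5'-bis(benzyloxy)-7,7'-dimethyl-4,4'-bis(triisopropylsilyloxy)-2,2'-binaphthalene-1,1'-diol, via 3-(benzyloxy)-5-methylbenzyne 8 (not isolated), via twofold oxa-bridged cycloadduct 9 (not isolated)
Conditions: n-BuLi (2.6 equiv, added dropwise to 7 and 4), THF, −78 °C to 0 °C, argon; aq NH4Cl; then SiO2 or PPTS (cat.), CH2Cl2, rt
Reagents that add atoms: none
Why: Iodine–lithium exchange on 4 and loss of lithium triflate from the o-lithioaryl triflate release aryne 8 at −78 °C without fluoride, so neither the silyl dienol ethers of 7 nor the aryl silyl ethers of the product are attacked. Each silyloxyfuran ring of 7 then adds across the strained triple bond in an asynchronous intermolecular [4+2] cycloaddition, the closest known reaction type being the cycloaddition of 3-alkoxybenzynes with 2-alkoxy- or 2-silyloxyfurans followed by ring opening to differentially protected naphthalene-1,4,5-triols. Ring A of each half thus closes by cycloaddition, C1–C8a and C4–C4a being formed together, and the bridged silyl ketal of 9 opens on mild acid by heterolysis of the bond between C4 and the bridge oxygen with loss of the C1 proton, which leaves the bridge oxygen as the C1 hydroxyl and the silyloxy group on C4. The four bridgehead stereocentres of 9 arise unselectively and are erased by this aromatisation, so no stereocontrol is needed. The step needs regiocontrol: the benzyloxy group distorts the aryne inductively so that the carbon remote from it (future C8a) is the electrophilic one, and it is met by the unsubstituted α-carbon of the silyl dienol ether, its most nucleophilic terminus, so C4–OSi lands peri to C5–OBn and the inter-furan bond becomes C2–C2'. Bond formation at the silyloxy terminus is late in the transition state, so the bulk of the triisopropylsilyl group should not override this electronic preference, and the excess of 4 drives both annulations to completion.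

Step 7
Reactants: 10 5,5'-bis(benzyloxy)-7,7'-dimethyl-4,4'-bis(triisopropylsilyloxy)-2,2'-binaphthalene-1,1'-diol
Product: 11 1,1',5,5'-tetrakis(benzyloxy)-7,7'-dimethyl-4,4'-bis(triisopropylsilyloxy)-2,2'-binaphthalene
Conditions: BnBr (3 equiv), K2CO3 (4 equiv), n-Bu4NI (cat.), degassed acetone, reflux, argon
Reagents that add atoms: benzyl bromide, BrCc1ccccc1
Why: Williamson etherification of the two naphthols with benzyl bromide and carbonate, conditions that leave aryl triisopropylsilyl ethers intact, caps the C1 oxygens so that the C4 oxygens can be addressed alone in the next step, and the exclusion of air guards the electron-rich binaphthol against oxidation.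

Step 8
Reactants: 11 1,1',5,5'-tetrakis(benzyloxy)-7,7'-dimethyl-4,4'-bis(triisopropylsilyloxy)-2,2'-binaphthalene
Product: 13 1,1',5,5'-tetrakis(benzyloxy)-4,4'-dimethoxy-7,7'-dimethyl-2,2'-binaphthalene, via dicesium 4,4'-diolate 12 (not isolated)
Conditions: CsF (6 equiv), MeI (10 equiv), DMF, rt, argon
Reagents that add atoms: iodomethane, CI
Why: Fluoride cleaves the two aryl O–Si bonds to the cesium naphthoxides, which are O-methylated in the same flask by iodomethane (desilylation followed by Williamson etherification), so the air-sensitive 4-naphthols are never isolated and the benzyl ethers are untouched.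

Step 9
Reactants: 13 1,1',5,5'-tetrakis(benzyloxy)-4,4'-dimethoxy-7,7'-dimethyl-2,2'-binaphthalene
Product: 14 4,4'-dimethoxy-7,7'-dimethyl-2,2'-binaphthalene-1,1',5,5'-tetrol (CNP0204479.0)
Conditions: H2 (1 atm), 10% Pd/C, THF/MeOH, rt; work-up under argon
Reagents that add atoms: none
Why: Catalytic hydrogenolysis over palladium cleaves all four benzylic C–O bonds at atmospheric pressure, conditions under which aryl methyl ethers and naphthalene rings are not reduced, and releases the tetrol.

**Compound list**

1 | orcinol (5-methylbenzene-1,3-diol) | Cc1cc(O)cc(O)c1 | starting material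
2 | 2-iodo-5-methylbenzene-1,3-diol | Cc1cc(O)c(I)c(O)c1 | intermediate
3 | 3-(benzyloxy)-2-iodo-5-methylphenol | Cc1cc(O)c(I)c(OCc2ccccc2)c1 | intermediate
4 | 3-(benzyloxy)-2-iodo-5-methylphenyl trifluoromethanesulfonate | Cc1cc(OCc2ccccc2)c(I)c(OS(=O)(=O)C(F)(F)F)c1 | intermediate
5 | 4-bromofuran-2(5H)-one | O=C1C=C(Br)CO1 | starting material
6 | [3,3'-bifuran]-5,5'(2H,2'H)-dione (4,4'-bi(furan-2(5H)-one)) | O=C1C=C(C2=CC(=O)OC2)CO1 | intermediate
7 | 5,5'-bis(triisopropylsilyloxy)-3,3'-bifuran | CC(C)[Si](C(C)C)(C(C)C)Oc1cc(-c2coc(O[Si](C(C)C)(C(C)C)C(C)C)c2)co1 | intermediate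
8 | 3-(benzyloxy)-5-methylbenzyne | CC1=CC#CC(OCc2ccccc2)=C1 | intermediate (not isolated)
9 | 5,5'-bis(benzyloxy)-7,7'-dimethyl-4,4'-bis(triisopropylsilyloxy)-1,1',4,4'-tetrahydro-1,4:1',4'-diepoxy-2,2'-binaphthalene (mixture of diastereomers) | CC(C)[Si](C(C)C)(C(C)C)OC12C=C(C3=CC4(O[Si](C(C)C)(C(C)C)C(C)C)OC3c3cc(C)cc(OCc5ccccc5)c34)C(O1)c1cc(C)cc(OCc3ccccc3)c12 | intermediate (not isolated)
10 | 5,5'-bis(benzyloxy)-7,7'-dimethyl-4,4'-bis(triisopropylsilyloxy)-2,2'-binaphthalene-1,1'-diol | CC(C)[Si](C(C)C)(C(C)C)Oc1cc(-c2cc(O[Si](C(C)C)(C(C)C)C(C)C)c3c(OCc4ccccc4)cc(C)cc3c2O)c(O)c2cc(C)cc(OCc3ccccc3)c12 | intermediate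
11 | 1,1',5,5'-tetrakis(benzyloxy)-7,7'-dimethyl-4,4'-bis(triisopropylsilyloxy)-2,2'-binaphthalene | CC(C)[Si](C(C)C)(C(C)C)Oc1cc(-c2cc(O[Si](C(C)C)(C(C)C)C(C)C)c3c(OCc4ccccc4)cc(C)cc3c2OCc2ccccc2)c(OCc2ccccc2)c2cc(C)cc(OCc3ccccc3)c12 | intermediate
12 | dicesium 1,1',5,5'-tetrakis(benzyloxy)-7,7'-dimethyl-2,2'-binaphthalene-4,4'-diolate | [Cs+].[Cs+].[O-]c1cc(-c2cc([O-])c3c(OCc4ccccc4)cc(C)cc3c2OCc2ccccc2)c(OCc2ccccc2)c2cc(C)cc(OCc3ccccc3)c12 | intermediate (not isolated)
13 | 1,1',5,5'-tetrakis(benzyloxy)-4,4'-dimethoxy-7,7'-dimethyl-2,2'-binaphthalene | COc1cc(-c2cc(OC)c3c(OCc4ccccc4)cc(C)cc3c2OCc2ccccc2)c(OCc2ccccc2)c2cc(C)cc(OCc3ccccc3)c12 | intermediate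
14 | 4,4'-dimethoxy-7,7'-dimethyl-2,2'-binaphthalene-1,1',5,5'-tetrol | COc1cc(-c2cc(OC)c3c(O)cc(C)cc3c2O)c(O)c2cc(C)cc(O)c12 | target

**Summary**

Total step count: 9. Longest linear sequence: 7 steps (steps 1, 2, 3, 6, 7, 8, 9).

Steps most likely to fail:

Step 6. The twofold annulation may stall after the first cycloaddition, or the aryne may be consumed by addition of the organolithium or of the aryllithium, because here the furan is the limiting partner and each molecule must capture two arynes. Separating regioisomeric dimers would add to the loss. The fallback forms the naphthalene first and the biaryl bond second. Setting out from 4, the same aryne 8 is generated (n-BuLi, THF, −78 °C) in the presence of an excess of commercial 2-(triisopropylsilyloxy)furan. This should give 5-(benzyloxy)-7-methyl-4-(triisopropylsilyloxy)-1,4-dihydro-1,4-epoxynaphthalene F1, which opens on silica to 5-(benzyloxy)-7-methyl-4-(triisopropylsilyloxy)naphthalen-1-ol F2; any regioisomer can be removed at this monomer stage. Oxidative ortho–ortho phenol coupling of F2 at C2, the only free position ortho to the hydroxyl (para is blocked by the silyloxy group), with Ag2O in CH2Cl2, followed by a Na2S2O4 wash to return any over-oxidised quinoid dimer to the diol, would give 10, where the route is rejoined.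

Step 4. Reductive loss of bromine or conjugate reduction of the butenolide by zinc may outrun the nickel-mediated coupling, and the sparingly soluble dione may coat the zinc surface. The fallback is a Stille cross-coupling of two differentiated butenolides. From 5, (Bu3Sn)2 and Pd(PPh3)4 in toluene at 100 °C should give 4-(tributylstannyl)furan-2(5H)-one F3. This is coupled with a second equivalent of 5 (Pd2(dba)3, AsPh3, CuI, DMF, 50 °C) to return to the route at 6.

Step 5. The dione 6 is a doubly activated Michael acceptor with acidic γ-protons and may oligomerise under amine base before both lactones are silylated, so that double enolisation remains incomplete. The fallback silylates before the C–C bond is made. From 5, TIPSOTf and Et3N in CH2Cl2 at 0 °C should give 4-bromo-2-(triisopropylsilyloxy)furan F4. A Stille–Kelly homocoupling under neutral conditions ((Me3Sn)2 0.5 equiv, Pd(PPh3)4, dioxane, 100 °C) then passes through trimethyl[5-(triisopropylsilyloxy)furan-3-yl]stannane F5, which couples with the remaining F4 and rejoins the route at 7.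

**Further compounds**

F1 | step 6 | 5-(benzyloxy)-7-methyl-4-(triisopropylsilyloxy)-1,4-dihydro-1,4-epoxynaphthalene (racemic) | CC(C)[Si](C(C)C)(C(C)C)OC12C=CC(O1)c1cc(C)cc(OCc3ccccc3)c12
F2 | step 6 | 5-(benzyloxy)-7-methyl-4-(triisopropylsilyloxy)naphthalen-1-ol | CC(C)[Si](C(C)C)(C(C)C)Oc1ccc(O)c2cc(C)cc(OCc3ccccc3)c12
F3 | step 4 | 4-(tributylstannyl)furan-2(5H)-one | CCCC[Sn](CCCC)(CCCC)C1=CC(=O)OC1
F4 | step 5 | 4-bromo-2-(triisopropylsilyloxy)furan | CC(C)[Si](C(C)C)(C(C)C)Oc1cc(Br)co1
F5 | step 5 | trimethyl[5-(triisopropylsilyloxy)furan-3-yl]stannane | CC(C)[Si](C(C)C)(C(C)C)Oc1cc([Sn](C)(C)C)co1
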